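The fifteen cage carbons of the target are an intact head-to-tail farnesyl chain, C5–C4=C3(Me)–C2–C1–C11=C10(Me)–C9–C8–C7=C6(Me)2, held together by three extra bonds, C5–C6, C5–C11 and C4–C10. Cutting these opens the cycloheptane, the cyclohexene and the cyclobutane C4–C5–C11–C10 at once and leaves an acyclic triene. Forward, (2E,6E)-farnesyl bromide 1 gives the diphosphate 2, which an α-longipinene synthase folds into α-longipinene 3, forming the three bonds and the stereocentres C4, C5, C10 and C11 in one operation. Oxygen follows: allylic oxidation at C1, enzymatic hydroxylation at C7 and then C8, isobutyrate at O8 and angelate at O7.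

Key step: step 2

Numbering and structure check: longipinane numbers are used throughout (C1 carbonyl, C2=C3 with methyl on C3, cyclobutane C4–C5–C11–C10, C6 gem-dimethyl, C7 and C8 ester carbons, C9 methylene, C10 methyl-bearing). The target is (4R,5S,7S,8S,10R,11R) with trans ester oxygens, C7–O on the side of the seven-membered ring where C4 lies and C8–O on the side where C11 lies. Its cage is that of (1R,2S,7R,8R)-α-longipinene, and no structure needed correction.

Assumption: the synthase chosen delivers the dextrorotatory (1R,2S,7R,8R) enantiomer of 3; this is confirmed by chiral GC before 3 is carried on.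

Step 1
Reactants: 1 (2E,6E)-farnesyl bromide
Product: 2 (2E,6E)-farnesyl diphosphate (isolated and used as its trisammonium salt)
Conditions: (n-Bu4N)3HP2O7, MeCN, 23 °C; Dowex 50W-X8 (NH4+ form), NH4HCO3 buffer (remaining n-Bu4N+ stays on the resin); cellulose chromatography, lyophilisation
Reagents that add atoms: tris(tetrabutylammonium) hydrogen diphosphate, CCCC[N+](CCCC)(CCCC)CCCC.CCCC[N+](CCCC)(CCCC)CCCC.CCCC[N+](CCCC)(CCCC)CCCC.OP(=O)([O-])OP(=O)([O-])[O-]
Why: SN2 diphosphorylation of the primary allylic bromide carbon (the later C5) by hydrogen diphosphate should proceed without allylic transposition, so both E olefins reach 2 unchanged and no stereocentre is involved.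

Step 2
Reactants: 2 (2E,6E)-farnesyl diphosphate
Product: 3 α-longipinene, (1R,2S,7R,8R)-2,6,6,9-tetramethyltricyclo[5.4.0.0(2,8)]undec-9-ene, which is (4R,5R,10S,11R) in longipinane numbering
Conditions: recombinant α-longipinene synthase (His-tagged, purified), MgCl2, HEPES buffer pH 7.3, DTT, 10% glycerol, pentane overlay, 30 °C; pentane phase through SiO2, then AgNO3–SiO2
Reagents that add atoms: none
Why: MgCl2-assisted ionisation of the diphosphate inside the enzyme, return of diphosphate to C3 and re-ionisation from the cisoid conformer give an allyl cation whose C5 end is attacked by C6 of the distal olefin (eleven-membered ring, charge on C7); a 1,3-hydride shift from C5 to C7 then places the charge in the C3–C4–C5 allyl unit, C11 of the central olefin bonds to C5, C4 of the C3=C4 olefin bonds to the resulting tertiary C10 cation, and loss of a proton from C2 leaves the C2=C3 double bond. The closest known reaction type is the diphosphate-ionising (class one) sesquiterpene synthase cascade through humulyl, himachalyl and longipinyl cations, which known synthases run on this very substrate to give α-longipinene. Ring closures: C5–C6 is a macrocyclisation to an eleven-membered ring, C5–C11 is a transannular 6-exo cation–olefin closure that divides it into the cyclohexene and the seven-membered ring C5–C6–C7–C8–C9–C10–C11, and C4–C10 is a 4-exo cation–olefin closure that completes the cyclobutane C4–C5–C11–C10. Stereocentres: the substrate is achiral, and because the tether C6–C9 can span C5 and C10 only on the cage face opposite the C1–C2–C3 bridge, the relative configuration of C4, C5, C10 and C11 is dictated by cage geometry, while the absolute sense (which face of the allyl cation at C5 meets C11) is fixed by the handed contour of the active site. The step needs product specificity (no early proton loss to humulene or himachalenes, no capture by water, no Wagner–Meerwein drift to longifolene) and one enantiomer; the substrate contributes the 2E,6E geometry and the 1,5-spacing of its three olefins that make each closure geometrically possible, and the water-free pocket that holds this fold makes the otherwise uphill four-ring closure and the C2 deprotonation the preferred exit.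

Step 3
Reactants: 3 α-longipinene
Product: 4 (4R,5S,10R,11R)-longipin-2-en-1-one
Conditions: CrO3, 3,5-dimethylpyrazole, CH2Cl2, −20 °C
Reagents that add atoms: chromium trioxide, O=[Cr](=O)=O
Why: Allylic oxidation with the hexavalent chromium–3,5-dimethylpyrazole complex should convert the only accessible ring allylic methylene, C1, into the enone carbonyl (the other ring allylic hydrogen sits on the cyclobutane bridgehead C4), in the way α-pinene gives verbenone; no stereocentre is formed or touched.

Step 4
Reactants: 4 (4R,5S,10R,11R)-longipin-2-en-1-one
Product: 5 (4R,5S,7R,10R,11R)-7-hydroxylongipin-2-en-1-one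
Conditions: P450 BM3 (CYP102A1) variant selected from an active-site mutant panel for C7 hydroxylation, NADP+ (cat.), D-glucose, glucose dehydrogenase, air, KH2PO4/K2HPO4 buffer pH 8.0, 2% EtOH, 25 °C
Reagents that add atoms: dioxygen, O=O
Why: Cytochrome P450 C–H hydroxylation (hydrogen abstraction and oxygen rebound with retention) at C7, the neopentylic ring methylene far from the deactivating enone, follows the known hydroxylation of methylenes next to gem-dimethyl carbons in terpenoid ketones and lactones by P450 BM3 mutants; the variant is screened for C7 selectivity and for replacing the C7 hydrogen on the ring side where C4 lies, which sets the 7R carbinol.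

Step 5
Reactants: 5 (4R,5S,7R,10R,11R)-7-hydroxylongipin-2-en-1-one
Product: 6 (4R,5S,7S,8S,10R,11R)-7,8-dihydroxylongipin-2-en-1-one (trans-diol)
Conditions: second P450 BM3 (CYP102A1) variant evolved on 5 for C8 hydroxylation, NADP+ (cat.), D-glucose, glucose dehydrogenase, air, KH2PO4/K2HPO4 buffer pH 8.0, 2% EtOH, 25 °C
Reagents that add atoms: dioxygen, O=O
Why: A second P450 hydroxylation should replace with retention the C8 hydrogen on the ring side where C11 lies and so give the trans-7,8-diol, a vicinal hydroxylation next to an existing carbinol with enzymatic precedent in the 16α-hydroxylation of 17β-hydroxy steroids and the 2α-hydroxylation of 3β-hydroxy triterpenoids; the C8 configuration is set by the enzyme pocket and C7 is untouched.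

Step 6
Reactants: 6 (4R,5S,7S,8S,10R,11R)-7,8-dihydroxylongipin-2-en-1-one; 7 isobutyryl chloride
Product: 8 (4R,5S,7S,8S,10R,11R)-7-hydroxy-8-isobutyryloxylongipin-2-en-1-one
Conditions: 7 (1.05 equiv), pyridine, CH2Cl2, −30 → 0 °C
Reagents that add atoms: none
Why: Kinetically controlled acyl chloride esterification should select the C8 hydroxyl because the C7 hydroxyl is neopentylic (flanked by the quaternary C6); only O–H bonds react, so no stereocentre changes.

Step 7
Reactants: 8 (4R,5S,7S,8S,10R,11R)-7-hydroxy-8-isobutyryloxylongipin-2-en-1-one; 9 angelic acid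
Product: 11 (4R,5S,7S,8S,10R,11R)-7-angeloyloxy-8-isobutyryloxylongipin-2-en-1-one (target), via angelic 2,4,6-trichlorobenzoic anhydride 10 (not isolated)
Conditions: 9, 2,4,6-Cl3C6H2COCl, Et3N, toluene, 23 °C; then 8, toluene, 80 °C
Reagents that add atoms: 2,4,6-trichlorobenzoyl chloride, O=C(Cl)c1c(Cl)cc(Cl)cc1Cl (its atoms are in 10, not in 11)
Why: Yamaguchi-type esterification through the mixed anhydride, run without DMAP, should acylate the hindered C7 hydroxyl at the unshielded angeloyl carbonyl and keep the Z geometry, because it avoids the nucleophile-catalysed addition–elimination that leads to tiglates; C7 and C8 keep their configurations since only the O–H bond reacts.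

Compound list
1 | (2E,6E)-farnesyl bromide, (2E,6E)-1-bromo-3,7,11-trimethyldodeca-2,6,10-triene | CC(C)=CCC/C(C)=C/CC/C(C)=C/CBr | starting material
2 | (2E,6E)-farnesyl diphosphate (handled as trisammonium salt) | CC(C)=CCC/C(C)=C/CC/C(C)=C/COP(=O)(O)OP(=O)(O)O | intermediate
3 | α-longipinene, (1R,2S,7R,8R)-2,6,6,9-tetramethyltricyclo[5.4.0.0(2,8)]undec-9-ene | C1CC[C@@]2(C)[C@@H]3CC=C(C)[C@H]2[C@@H]3C1(C)C | intermediate
4 | (4R,5S,10R,11R)-longipin-2-en-1-one | C1CC[C@@]2(C)[C@@H]3C(=O)C=C(C)[C@H]2[C@@H]3C1(C)C | intermediate
5 | (4R,5S,7R,10R,11R)-7-hydroxylongipin-2-en-1-one | O[C@@H]1CC[C@@]2(C)[C@@H]3C(=O)C=C(C)[C@H]2[C@@H]3C1(C)C | intermediate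
6 | (4R,5S,7S,8S,10R,11R)-7,8-dihydroxylongipin-2-en-1-one | O[C@@H]1[C@@H](O)C[C@@]2(C)[C@@H]3C(=O)C=C(C)[C@H]2[C@@H]3C1(C)C | intermediate
7 | isobutyryl chloride | CC(C)C(=O)Cl | starting material
8 | (4R,5S,7S,8S,10R,11R)-7-hydroxy-8-isobutyryloxylongipin-2-en-1-one | O[C@@H]1[C@@H](OC(=O)C(C)C)C[C@@]2(C)[C@@H]3C(=O)C=C(C)[C@H]2[C@@H]3C1(C)C | intermediate
9 | angelic acid, (Z)-2-methylbut-2-enoic acid | C/C=C(/C)C(=O)O | starting material
10 | angelic 2,4,6-trichlorobenzoic anhydride | C/C=C(/C)C(=O)OC(=O)c1c(Cl)cc(Cl)cc1Cl | intermediate
11 | (4R,5S,7S,8S,10R,11R)-7-angeloyloxy-8-isobutyryloxylongipin-2-en-1-one | C/C=C(/C)C(=O)O[C@@H]1[C@@H](OC(=O)C(C)C)C[C@@]2(C)[C@@H]3C(=O)C=C(C)[C@H]2[C@@H]3C1(C)C | target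

Total step count: 7. Longest linear sequence: 7 steps (1 to 11).

Steps most likely to fail

1. Step 5 (second enzymatic hydroxylation). What may go wrong: over-oxidation of the C7 carbinol to the ketone, attack at C9 or a methyl group instead of C8, or oxygen delivery to the wrong face of C8. The fallback sets out from 5, returns at 8 and makes step 6 unnecessary. Compound 5 (either C7 epimer serves) is dehydrated with Martin sulfurane, Ph2S[OC(CF3)2Ph]2, in CH2Cl2 to (4R,5S,10R,11R)-longipina-2,7-dien-1-one F1; because C6 is quaternary, elimination can only run toward C8. mCPBA with NaHCO3 in CH2Cl2 should epoxidise the isolated C7=C8 olefin and leave the electron-poor enone alone. The olefin lies in the local mirror plane of the cage, so little substrate bias is expected, and the (7S,8R)-7,8-epoxylongipin-2-en-1-one F2 (oxygen on the side of C4) has to be separated by chromatography from its (7R,8S) diastereomer F3. Heating F2 with i-PrCO2Cs in isobutyric acid/DMF should open the oxirane by SN2 attack at C8, the carbon remote from the quaternary C6, with inversion, giving the trans hydroxy ester 8 directly.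

2. Step 4 (first enzymatic hydroxylation). What may go wrong: poor site selectivity (attack at the more exposed C8–H, at C9 or at a methyl group) or oxygen delivery to the wrong face of C7. The fallback sets out from 4 and returns at 8. The site demand is relaxed to the most exposed methylene: a C8-selective variant from the same panel gives (4R,5S,8R,10R,11R)-8-hydroxylongipin-2-en-1-one F4 (either epimer serves). Martin sulfurane dehydrates it to a mixture of longipina-2,7-dien-1-one F1 and its regioisomer longipina-2,8-dien-1-one F5, which are separated on AgNO3-impregnated silica. F1 is then epoxidised and the (7S,8R)-epoxide F2 opened with isobutyrate as described under step 5, so that both carbinol configurations come from the epoxide and not from the enzyme. A 7-hydroxy product of the wrong configuration can be used in the same way through F1.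

3. Step 7 (angeloylation). What may go wrong: Z to E isomerisation of the angeloyl group (tiglate formation) during slow acylation of the neopentylic C7 hydroxyl, and migration of the isobutyryl group from O8 to O7. The fallback sets out from 8 and returns at 11. The Z olefin is built on the ester instead of being carried in: 8 is esterified with 2-[bis(2,2,2-trifluoroethoxy)phosphoryl]propanoic acid (DCC, DMAP, CH2Cl2, 23 °C) to the 7-phosphonopropanoate ester F6 (epimers at the phosphonate carbon). A Still–Gennari olefination of F6 with acetaldehyde (KN(SiMe3)2, 18-crown-6, THF, −78 °C) should then deliver the Z-trisubstituted enoate, which is the angelate 11.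

Further compounds
F1 | step 5 | (4R,5S,10R,11R)-longipina-2,7-dien-1-one | C1=CC[C@@]2(C)[C@@H]3C(=O)C=C(C)[C@H]2[C@@H]3C1(C)C
F2 | step 5 | (4R,5S,7S,8R,10R,11R)-7,8-epoxylongipin-2-en-1-one (oxirane oxygen on the side of C4) | O1[C@@H]2[C@H]1C[C@@]3(C)[C@@H]4C(=O)C=C(C)[C@H]3[C@@H]4C2(C)C
F3 | step 5 | (4R,5S,7R,8S,10R,11R)-7,8-epoxylongipin-2-en-1-one (oxirane oxygen on the side of C11) | O1[C@H]2[C@@H]1C[C@@]3(C)[C@@H]4C(=O)C=C(C)[C@H]3[C@@H]4C2(C)C
F4 | step 4 | (4R,5S,8R,10R,11R)-8-hydroxylongipin-2-en-1-one | C1[C@@H](O)C[C@@]2(C)[C@@H]3C(=O)C=C(C)[C@H]2[C@@H]3C1(C)C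
F5 | step 4 | (4R,5S,10R,11R)-longipina-2,8-dien-1-one | C1C=C[C@@]2(C)[C@@H]3C(=O)C=C(C)[C@H]2[C@@H]3C1(C)C
F6 | step 7 | (4R,5S,7S,8S,10R,11R)-7-{2-[bis(2,2,2-trifluoroethoxy)phosphoryl]propanoyloxy}-8-isobutyryloxylongipin-2-en-1-one | CC(C(=O)O[C@@H]1[C@@H](OC(=O)C(C)C)C[C@@]2(C)[C@@H]3C(=O)C=C(C)[C@H]2[C@@H]3C1(C)C)P(=O)(OCC(F)(F)F)OCC(F)(F)F
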